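**Retrosynthetic overview**

1. Feature: in the dihydrofuran fused to the catechol-type ring B (O1', C2', C3'; unprimed locants are used for the dihydrofuran on the resorcinol-type ring A), C2' is a benzylic CH bound to O1' and to a 4-hydroxyphenyl ring. It is the former CH2 of a 4-methoxybenzyl ether on the ring-B phenol oxygen, five atoms away from C3'.
2. Last disconnections: the seven O-methyl groups (BBr3), then O1–C2 and C2–C3 of the ring-A dihydrofuran by [4+1] annulation of a ring-A ortho-quinone methide with a chiral 4-methoxybenzylidene sulfonium ylide.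
3. The methide carbon (C3) is the aldehyde carbon of 5-bromovanillin. Ring A is attached to it as an aryllithium that already carries the (E)-4-methoxystyryl group (Horner–Wadsworth–Emmons), and its ortho phenol is freed by chelation-controlled demethylation of the derived ketone.
4. C3'–aryl: nickel/photoredox decarboxylative arylation of the C3' acid, trans to the C2' aryl. C2'–C3': enantioselective dirhodium carbene insertion of an aryldiazoacetate into the O-benzylic C–H bond.
5. Ring order: rings A and B are bought; the ring-B dihydrofuran closes in step 6 and the ring-A dihydrofuran in step 17.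

Key step: step 6

Assumption: Rh2(S-PTTL)4 is taken to select the benzylic hydrogen that gives C2' R, and the (1R,4R,5R)-sulfide to give C2 S/C3 S, by analogy with their usual facial preferences; each is to be confirmed on first use, and the mirror-image catalyst or sulfide is the remedy.

**Route**

Step 1
Reactants: 1 5-bromovanillin; 2 4-methoxybenzyl chloride
Product: 3 3-bromo-5-methoxy-4-[(4-methoxybenzyl)oxy]benzaldehyde
Conditions: K2CO3, DMF, 60 °C
Reagents that add atoms: 4-methoxybenzyl chloride 2, COc1ccc(CCl)cc1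
Why: Williamson ether synthesis on the acidic, hindered phenol with a reactive benzylic chloride; the aldehyde is inert to carbonate.

Step 2
Reactants: 3 3-bromo-5-methoxy-4-[(4-methoxybenzyl)oxy]benzaldehyde
Product: 4 2-{3-bromo-5-methoxy-4-[(4-methoxybenzyl)oxy]phenyl}-1,3-dioxolane
Conditions: ethylene glycol, PPTS (cat.), toluene, reflux (Dean–Stark)
Reagents that add atoms: ethylene glycol, OCCO
Why: Acetalisation with azeotropic removal of water masks the aldehyde against enolate, diazo and carbene chemistry; the weak acid PPTS should spare the aryl 4-methoxybenzyl ether.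

Step 3
Reactants: 4 2-{3-bromo-5-methoxy-4-[(4-methoxybenzyl)oxy]phenyl}-1,3-dioxolane; 5 dimethyl malonate
Product: 6 dimethyl 2-{5-(1,3-dioxolan-2-yl)-3-methoxy-2-[(4-methoxybenzyl)oxy]phenyl}malonate
Conditions: Pd(OAc)2 (2 mol%), P(t-Bu)3·HBF4 (4 mol%), K3PO4, toluene, 90 °C
Reagents that add atoms: dimethyl malonate 5, COC(=O)CC(=O)OC
Why: Palladium-catalysed α-arylation of a malonate enolate; the bulky electron-rich phosphine allows oxidative addition and reductive elimination at the ortho-alkoxy aryl bromide, and acetal and ether are stable to phosphate base.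

Step 4
Reactants: 6 dimethyl 2-{5-(1,3-dioxolan-2-yl)-3-methoxy-2-[(4-methoxybenzyl)oxy]phenyl}malonate
Product: 7 methyl 2-{5-(1,3-dioxolan-2-yl)-3-methoxy-2-[(4-methoxybenzyl)oxy]phenyl}acetate
Conditions: LiCl, H2O, DMSO, 140 °C
Reagents that add atoms: none
Why: Krapcho dealkoxycarbonylation (chloride attacks one ester methyl, the aryl-stabilised carbanion loses CO2 and is protonated) under neutral conditions that keep the acetal.

Step 5
Reactants: 7 methyl 2-{5-(1,3-dioxolan-2-yl)-3-methoxy-2-[(4-methoxybenzyl)oxy]phenyl}acetate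
Product: 8 methyl 2-diazo-2-{5-(1,3-dioxolan-2-yl)-3-methoxy-2-[(4-methoxybenzyl)oxy]phenyl}acetate
Conditions: p-ABSA, DBU, MeCN, 0 °C → rt
Reagents that add atoms: 4-acetamidobenzenesulfonyl azide (p-ABSA), CC(=O)Nc1ccc(cc1)S(=O)(=O)N=[N+]=[N-]
Why: Regitz diazo transfer to the arylacetate enolate, the standard entry to aryldiazoacetates.

Step 6
Reactants: 8 methyl 2-diazo-2-{5-(1,3-dioxolan-2-yl)-3-methoxy-2-[(4-methoxybenzyl)oxy]phenyl}acetate
Product: 10 methyl (2R,3R)-5-(1,3-dioxolan-2-yl)-7-methoxy-2-(4-methoxyphenyl)-2,3-dihydro-1-benzofuran-3-carboxylate, via cis ester 9 (not isolated)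
Conditions: Rh2(S-PTTL)4 (2 mol%), toluene, −60 °C, slow addition of 8; then NaOMe, MeOH, 0 °C → rt
Reagents that add atoms: none
Why: Rh2(S-PTTL)4, dirhodium tetrakis[N-phthaloyl-(S)-tert-leucinate] (divalent rhodium), expels N2 from 8 to give a donor/acceptor rhodium carbene that inserts into one benzylic C–H bond of the neighbouring 4-methoxybenzyl ether through a concerted, hydride-transfer-like three-centre transition state, forming C2'–C3'. The closest known reaction is the dirhodium-carboxylate-catalysed enantioselective intramolecular C–H insertion of 2-(benzyloxy)aryl diazoacetates to 2-aryl-2,3-dihydrobenzofuran-3-carboxylates. The dihydrofuran closes by 1,5 C–H insertion, the carbene carbon C3' bonding to the fifth atom C2' across C3a', C7a' and O1'. C2' is set by the chiral ligand sphere, which chooses between the two enantiotopic benzylic hydrogens (R expected), while C3' forms cis (9) under kinetic control and is then equilibrated by methoxide through the ester enolate to the trans ester 10 without touching C2'. The step needs site selectivity for the O-benzylic CH2 over the methoxy C–H bonds, the arene π-systems and the acetal C–H of a second molecule. This is secured by the five-atom spacing, by activation of that C–H bond through the ether oxygen and the 4-methoxyphenyl group, by the two ortho substituents that hold the benzyloxy group beside the carbene, and by dilution at low temperature.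

Step 7
Reactants: 10 methyl (2R,3R)-5-(1,3-dioxolan-2-yl)-7-methoxy-2-(4-methoxyphenyl)-2,3-dihydro-1-benzofuran-3-carboxylate
Product: 11 (2R,3R)-5-(1,3-dioxolan-2-yl)-7-methoxy-2-(4-methoxyphenyl)-2,3-dihydro-1-benzofuran-3-carboxylic acid
Conditions: LiOH·H2O, THF/MeOH/H2O, rt; then cold dilute HCl to pH 4
Reagents that add atoms: lithium hydroxide (hydroxide oxygen), [Li+].[OH-]
Why: Ester saponification; the trans arrangement is the thermodynamic one under base, and brief cold acidification to pH 4 should leave the dioxolane intact.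

Step 8
Reactants: 11 (2R,3R)-5-(1,3-dioxolan-2-yl)-7-methoxy-2-(4-methoxyphenyl)-2,3-dihydro-1-benzofuran-3-carboxylic acid; 12 1-bromo-3,5-dimethoxybenzene
Product: 13 2-[(2R,3R)-3-(3,5-dimethoxyphenyl)-7-methoxy-2-(4-methoxyphenyl)-2,3-dihydro-1-benzofuran-5-yl]-1,3-dioxolane
Conditions: Ir[dF(CF3)ppy]2(dtbbpy)PF6 (1 mol%), NiCl2(dme) (10 mol%), 4,4'-di-tert-butyl-2,2'-bipyridine (15 mol%), Cs2CO3, DMF, blue LEDs, rt
Reagents that add atoms: 1-bromo-3,5-dimethoxybenzene 12, COc1cc(Br)cc(OC)c1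
Why: Iridium/nickel photoredox decarboxylative arylation: the carboxylate is oxidised and loses CO2 to a planar benzylic C3' radical, which the aryl–nickel species should capture on the face away from the C2' aryl group, so reductive elimination gives the 2',3'-trans product (C3' R, substrate control).

Step 9
Reactants: 13 2-[(2R,3R)-3-(3,5-dimethoxyphenyl)-7-methoxy-2-(4-methoxyphenyl)-2,3-dihydro-1-benzofuran-5-yl]-1,3-dioxolane
Product: 14 (2R,3R)-3-(3,5-dimethoxyphenyl)-7-methoxy-2-(4-methoxyphenyl)-2,3-dihydro-1-benzofuran-5-carbaldehyde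
Conditions: 1 M HCl, THF, 0 °C → rt
Reagents that add atoms: water, O
Why: Acid hydrolysis of the aryl dioxolane, which is fast for this electron-rich arene, so that dilute acid at room temperature should not ionise the benzylic C2'–O bond.

Step 10
Reactants: 15 2-bromo-3,5-dimethoxybenzaldehyde; 16 diethyl (4-methoxybenzyl)phosphonate
Product: 17 2-bromo-1,5-dimethoxy-3-[(E)-2-(4-methoxyphenyl)ethenyl]benzene
Conditions: NaH, THF, 0 °C → rt
Reagents that add atoms: diethyl (4-methoxybenzyl)phosphonate 16, CCOP(=O)(Cc1ccc(OC)cc1)OCC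
Why: Horner–Wadsworth–Emmons olefination with a benzylic phosphonate, which gives the (E)-stilbene and places the styryl group on ring A before the fragments are joined.

Step 11
Reactants: 17 2-bromo-1,5-dimethoxy-3-[(E)-2-(4-methoxyphenyl)ethenyl]benzene; 14 (2R,3R)-3-(3,5-dimethoxyphenyl)-7-methoxy-2-(4-methoxyphenyl)-2,3-dihydro-1-benzofuran-5-carbaldehyde
Product: 19 {2,4-dimethoxy-6-[(E)-2-(4-methoxyphenyl)ethenyl]phenyl}[(2R,3R)-3-(3,5-dimethoxyphenyl)-7-methoxy-2-(4-methoxyphenyl)-2,3-dihydro-1-benzofuran-5-yl]methanol (both carbinol epimers), via aryllithium 18 (not isolated)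
Conditions: 17, n-BuLi, THF, −78 °C; then 14, −78 → −20 °C; H2O
Reagents that add atoms: bromostilbene 17 (as aryllithium 18), COc1ccc(/C=C/c2cc(OC)cc(OC)c2Br)cc1
Why: Bromine–lithium exchange followed by 1,2-addition of the aryllithium to the non-enolisable aldehyde fixes the ring A–C3 bond at the position between an oxygen and the styryl group; the new carbinol centre is uncontrolled and is removed in step 12.

Step 12
Reactants: 19 the diaryl carbinol (both epimers)
Product: 20 {2,4-dimethoxy-6-[(E)-2-(4-methoxyphenyl)ethenyl]phenyl}[(2R,3R)-3-(3,5-dimethoxyphenyl)-7-methoxy-2-(4-methoxyphenyl)-2,3-dihydro-1-benzofuran-5-yl]methanone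
Conditions: MnO2 (activated, excess), CH2Cl2, rt
Reagents that add atoms: none
Why: Neutral oxidation of a doubly benzylic alcohol to the diaryl ketone, avoiding the acid that would ionise this electron-rich benzhydrol next to the stilbene.

Step 13
Reactants: 20 the 2,4-dimethoxyaryl ketone
Product: 21 {2-hydroxy-4-methoxy-6-[(E)-2-(4-methoxyphenyl)ethenyl]phenyl}[(2R,3R)-3-(3,5-dimethoxyphenyl)-7-methoxy-2-(4-methoxyphenyl)-2,3-dihydro-1-benzofuran-5-yl]methanone
Conditions: BCl3 (2 equiv), CH2Cl2, −78 → −20 °C; aq. NaHCO3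
Reagents that add atoms: none
Why: Chelation-controlled demethylation: BCl3 bridges the ketone oxygen and the ortho methoxy oxygen of ring A, so chloride should cleave only that methyl ether at low temperature and leave the six unchelated ones.

Step 14
Reactants: 21 the ortho-hydroxyaryl ketone
Product: 22 2-{[(2R,3R)-3-(3,5-dimethoxyphenyl)-7-methoxy-2-(4-methoxyphenyl)-2,3-dihydro-1-benzofuran-5-yl](hydroxy)methyl}-5-methoxy-3-[(E)-2-(4-methoxyphenyl)ethenyl]phenol (both carbinol epimers)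
Conditions: NaBH4, THF/MeOH, 0 °C; neutral work-up, used crude
Reagents that add atoms: none
Why: Hydride reduction of the ortho-hydroxybenzophenone to the ortho-hydroxybenzhydrol; the carbinol configuration is irrelevant because the carbon becomes trigonal in step 17.

Step 15
Reactants: 22 the ortho-hydroxybenzhydrol
Product: 23 2-{[(2R,3R)-3-(3,5-dimethoxyphenyl)-7-methoxy-2-(4-methoxyphenyl)-2,3-dihydro-1-benzofuran-5-yl](4-methylbenzenesulfonyl)methyl}-5-methoxy-3-[(E)-2-(4-methoxyphenyl)ethenyl]phenol (both epimers)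
Conditions: p-toluenesulfinic acid (freshly liberated from its sodium salt), MgSO4, CH2Cl2, rt
Reagents that add atoms: p-toluenesulfinic acid, Cc1ccc(cc1)S(=O)O
Why: SN1 substitution: the strongly stabilised benzhydryl cation forms under the weak sulfinic acid and is captured at sulfur by the soft sulfinate, giving a storable ortho-quinone methide precursor.

Step 16
Reactants: 24 (1R,4R,5R)-4,7,7-trimethyl-6-thiabicyclo[3.2.1]octane (isothiocineole); 2 4-methoxybenzyl chloride
Product: 25 (1R,4R,5R)-6-(4-methoxybenzyl)-4,7,7-trimethyl-6-thiabicyclo[3.2.1]octan-6-ium tetrafluoroborate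
Conditions: NaBF4, acetone, rt
Reagents that add atoms: 4-methoxybenzyl chloride 2, COc1ccc(CCl)cc1; sodium tetrafluoroborate, [Na+].F[B-](F)(F)F
Why: S-alkylation of the sulfide by the reactive benzylic chloride, driven by precipitation of NaCl and pairing of the sulfonium ion with the non-nucleophilic tetrafluoroborate.

Step 17
Reactants: 23 the ortho-hydroxybenzhydryl sulfone; 25 the chiral 4-methoxybenzylsulfonium tetrafluoroborate
Product: 28 (2S,3S)-3-[(2R,3R)-3-(3,5-dimethoxyphenyl)-7-methoxy-2-(4-methoxyphenyl)-2,3-dihydro-1-benzofuran-5-yl]-6-methoxy-2-(4-methoxyphenyl)-4-[(E)-2-(4-methoxyphenyl)ethenyl]-2,3-dihydro-1-benzofuran (heptamethyl ether of the target), via ortho-quinone methide 26 (not isolated), via sulfonium ylide 27 (not isolated)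
Conditions: Cs2CO3, MeCN/CH2Cl2, −20 °C → rt
Reagents that add atoms: sulfonium salt 25, C[C@@H]1CC[C@@H]2C[C@H]1[S+](Cc1ccc(OC)cc1)C2(C)C.F[B-](F)(F)F
Why: Proposed new method: carbonate expels sulfinate from the phenoxide of 23 to give ortho-quinone methide 26 and deprotonates 25 to ylide 27, whose carbanion adds to the methide carbon (C3) and whose sulfonium group is then displaced with inversion by the ring-A phenoxide in a 5-exo-tet closure (formal [4+1] annulation), the rigid bicyclic sulfide being expected to expose one ylide face and the anti approach of the two aryl groups to give the 2,3-trans ring with C2 S and C3 S; the closest known reactions are the base-mediated, trans-selective [4+1] annulations of ortho-quinone methides from 2-(sulfonylalkyl)phenols with sulfonium ylides and the asymmetric epoxidations of aldehydes by benzylides of this same sulfide.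

Step 18
Reactants: 28 the heptamethyl ether
Product: 29 (2S,3S)-3-[(2R,3R)-3-(3,5-dihydroxyphenyl)-7-hydroxy-2-(4-hydroxyphenyl)-2,3-dihydro-1-benzofuran-5-yl]-2-(4-hydroxyphenyl)-4-[(E)-2-(4-hydroxyphenyl)ethenyl]-2,3-dihydro-1-benzofuran-6-ol (CNP0172909.1)
Conditions: BBr3 (excess), CH2Cl2, −78 → 0 °C; then MeOH, H2O
Reagents that add atoms: none
Why: Lewis-acid cleavage of all seven aryl methyl ethers; C3 and C3' cannot epimerise and any reversible opening of the benzylic C2–O or C2'–O bond should reclose to the more stable trans rings, so the four stereocenters are expected to persist.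

**Compound list**

1 | 5-bromovanillin | COc1cc(C=O)cc(Br)c1O | starting material
2 | 4-methoxybenzyl chloride | COc1ccc(CCl)cc1 | starting material
3 | 3-bromo-5-methoxy-4-[(4-methoxybenzyl)oxy]benzaldehyde | COc1cc(C=O)cc(Br)c1OCc1ccc(OC)cc1 | intermediate
4 | 2-{3-bromo-5-methoxy-4-[(4-methoxybenzyl)oxy]phenyl}-1,3-dioxolane | COc1cc(C2OCCO2)cc(Br)c1OCc1ccc(OC)cc1 | intermediate
5 | dimethyl malonate | COC(=O)CC(=O)OC | starting material
6 | dimethyl 2-{5-(1,3-dioxolan-2-yl)-3-methoxy-2-[(4-methoxybenzyl)oxy]phenyl}malonate | COC(=O)C(C(=O)OC)c1cc(C2OCCO2)cc(OC)c1OCc1ccc(OC)cc1 | intermediate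
7 | methyl 2-{5-(1,3-dioxolan-2-yl)-3-methoxy-2-[(4-methoxybenzyl)oxy]phenyl}acetate | COC(=O)Cc1cc(C2OCCO2)cc(OC)c1OCc1ccc(OC)cc1 | intermediate
8 | methyl 2-diazo-2-{5-(1,3-dioxolan-2-yl)-3-methoxy-2-[(4-methoxybenzyl)oxy]phenyl}acetate | COC(=O)C(=[N+]=[N-])c1cc(C2OCCO2)cc(OC)c1OCc1ccc(OC)cc1 | intermediate
9 | methyl (2R,3S)-5-(1,3-dioxolan-2-yl)-7-methoxy-2-(4-methoxyphenyl)-2,3-dihydro-1-benzofuran-3-carboxylate (cis ester) | C1COC(O1)c1cc(OC)c2c(c1)[C@H](C(=O)OC)[C@H](c1ccc(OC)cc1)O2 | intermediate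
10 | methyl (2R,3R)-5-(1,3-dioxolan-2-yl)-7-methoxy-2-(4-methoxyphenyl)-2,3-dihydro-1-benzofuran-3-carboxylate (trans ester) | C1COC(O1)c1cc(OC)c2c(c1)[C@@H](C(=O)OC)[C@H](c1ccc(OC)cc1)O2 | intermediate
11 | (2R,3R)-5-(1,3-dioxolan-2-yl)-7-methoxy-2-(4-methoxyphenyl)-2,3-dihydro-1-benzofuran-3-carboxylic acid | C1COC(O1)c1cc(OC)c2c(c1)[C@@H](C(=O)O)[C@H](c1ccc(OC)cc1)O2 | intermediate
12 | 1-bromo-3,5-dimethoxybenzene | COc1cc(Br)cc(OC)c1 | starting material
13 | 2-[(2R,3R)-3-(3,5-dimethoxyphenyl)-7-methoxy-2-(4-methoxyphenyl)-2,3-dihydro-1-benzofuran-5-yl]-1,3-dioxolane | C1COC(O1)c1cc(OC)c2c(c1)[C@@H](c1cc(OC)cc(OC)c1)[C@H](c1ccc(OC)cc1)O2 | intermediate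
14 | (2R,3R)-3-(3,5-dimethoxyphenyl)-7-methoxy-2-(4-methoxyphenyl)-2,3-dihydro-1-benzofuran-5-carbaldehyde | O=Cc1cc(OC)c2c(c1)[C@@H](c1cc(OC)cc(OC)c1)[C@H](c1ccc(OC)cc1)O2 | intermediate
15 | 2-bromo-3,5-dimethoxybenzaldehyde | COc1cc(OC)c(Br)c(C=O)c1 | starting material
16 | diethyl (4-methoxybenzyl)phosphonate | CCOP(=O)(Cc1ccc(OC)cc1)OCC | starting material
17 | 2-bromo-1,5-dimethoxy-3-[(E)-2-(4-methoxyphenyl)ethenyl]benzene | COc1ccc(/C=C/c2cc(OC)cc(OC)c2Br)cc1 | intermediate
18 | {2,4-dimethoxy-6-[(E)-2-(4-methoxyphenyl)ethenyl]phenyl}lithium | COc1ccc(/C=C/c2cc(OC)cc(OC)c2[Li])cc1 | intermediate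
19 | {2,4-dimethoxy-6-[(E)-2-(4-methoxyphenyl)ethenyl]phenyl}[(2R,3R)-3-(3,5-dimethoxyphenyl)-7-methoxy-2-(4-methoxyphenyl)-2,3-dihydro-1-benzofuran-5-yl]methanol (carbinol centre undefined) | COc1ccc(/C=C/c2cc(OC)cc(OC)c2C(O)c2cc(OC)c3c(c2)[C@@H](c2cc(OC)cc(OC)c2)[C@H](c2ccc(OC)cc2)O3)cc1 | intermediate
20 | {2,4-dimethoxy-6-[(E)-2-(4-methoxyphenyl)ethenyl]phenyl}[(2R,3R)-3-(3,5-dimethoxyphenyl)-7-methoxy-2-(4-methoxyphenyl)-2,3-dihydro-1-benzofuran-5-yl]methanone | COc1ccc(/C=C/c2cc(OC)cc(OC)c2C(=O)c2cc(OC)c3c(c2)[C@@H](c2cc(OC)cc(OC)c2)[C@H](c2ccc(OC)cc2)O3)cc1 | intermediate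
21 | {2-hydroxy-4-methoxy-6-[(E)-2-(4-methoxyphenyl)ethenyl]phenyl}[(2R,3R)-3-(3,5-dimethoxyphenyl)-7-methoxy-2-(4-methoxyphenyl)-2,3-dihydro-1-benzofuran-5-yl]methanone | COc1ccc(/C=C/c2cc(OC)cc(O)c2C(=O)c2cc(OC)c3c(c2)[C@@H](c2cc(OC)cc(OC)c2)[C@H](c2ccc(OC)cc2)O3)cc1 | intermediate
22 | 2-{[(2R,3R)-3-(3,5-dimethoxyphenyl)-7-methoxy-2-(4-methoxyphenyl)-2,3-dihydro-1-benzofuran-5-yl](hydroxy)methyl}-5-methoxy-3-[(E)-2-(4-methoxyphenyl)ethenyl]phenol (carbinol centre undefined) | COc1ccc(/C=C/c2cc(OC)cc(O)c2C(O)c2cc(OC)c3c(c2)[C@@H](c2cc(OC)cc(OC)c2)[C@H](c2ccc(OC)cc2)O3)cc1 | intermediate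
23 | 2-{[(2R,3R)-3-(3,5-dimethoxyphenyl)-7-methoxy-2-(4-methoxyphenyl)-2,3-dihydro-1-benzofuran-5-yl](4-methylbenzenesulfonyl)methyl}-5-methoxy-3-[(E)-2-(4-methoxyphenyl)ethenyl]phenol (sulfonyl-bearing centre undefined) | COc1ccc(/C=C/c2cc(OC)cc(O)c2C(c2cc(OC)c3c(c2)[C@@H](c2cc(OC)cc(OC)c2)[C@H](c2ccc(OC)cc2)O3)S(=O)(=O)c2ccc(C)cc2)cc1 | intermediate
24 | (1R,4R,5R)-4,7,7-trimethyl-6-thiabicyclo[3.2.1]octane (isothiocineole) | C[C@@H]1CC[C@@H]2C[C@H]1SC2(C)C | starting material
25 | (1R,4R,5R)-6-(4-methoxybenzyl)-4,7,7-trimethyl-6-thiabicyclo[3.2.1]octan-6-ium tetrafluoroborate | C[C@@H]1CC[C@@H]2C[C@H]1[S+](Cc1ccc(OC)cc1)C2(C)C.F[B-](F)(F)F | intermediate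
26 | 6-{[(2R,3R)-3-(3,5-dimethoxyphenyl)-7-methoxy-2-(4-methoxyphenyl)-2,3-dihydro-1-benzofuran-5-yl]methylidene}-3-methoxy-5-[(E)-2-(4-methoxyphenyl)ethenyl]cyclohexa-2,4-dien-1-one (ortho-quinone methide) | COc1ccc(/C=C/C2=CC(OC)=CC(=O)C2=Cc2cc(OC)c3c(c2)[C@@H](c2cc(OC)cc(OC)c2)[C@H](c2ccc(OC)cc2)O3)cc1 | intermediate
27 | (4-methoxyphenyl)[(1R,4R,5R)-4,7,7-trimethyl-6-thiabicyclo[3.2.1]octan-6-ium-6-yl]methanide (sulfonium ylide) | C[C@@H]1CC[C@@H]2C[C@H]1[S+]([CH-]c1ccc(OC)cc1)C2(C)C | intermediate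
28 | (2S,3S)-3-[(2R,3R)-3-(3,5-dimethoxyphenyl)-7-methoxy-2-(4-methoxyphenyl)-2,3-dihydro-1-benzofuran-5-yl]-6-methoxy-2-(4-methoxyphenyl)-4-[(E)-2-(4-methoxyphenyl)ethenyl]-2,3-dihydro-1-benzofuran | COc1ccc(/C=C/c2cc(OC)cc3c2[C@H](c2cc(OC)c4c(c2)[C@@H](c2cc(OC)cc(OC)c2)[C@H](c2ccc(OC)cc2)O4)[C@@H](c2ccc(OC)cc2)O3)cc1 | intermediate
29 | (2S,3S)-3-[(2R,3R)-3-(3,5-dihydroxyphenyl)-7-hydroxy-2-(4-hydroxyphenyl)-2,3-dihydro-1-benzofuran-5-yl]-2-(4-hydroxyphenyl)-4-[(E)-2-(4-hydroxyphenyl)ethenyl]-2,3-dihydro-1-benzofuran-6-ol (CNP0172909.1) | Oc1ccc(/C=C/c2cc(O)cc3c2[C@H](c2cc(O)c4c(c2)[C@@H](c2cc(O)cc(O)c2)[C@H](c2ccc(O)cc2)O4)[C@@H](c2ccc(O)cc2)O3)cc1 | target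

**Step count and risks**

Total step count: 18. Longest linear sequence: 16 steps (steps 1–9, 11–15, 17 and 18, from 5-bromovanillin).

Steps most likely to fail:

1. Step 17. The ylide may add to the hindered methide carbon without sufficient discrimination between the two faces of the quinone methide, or the 4-methoxybenzylsulfonium ion may ionise before the ylide forms, so that the sulfide does not control C3. The fallback uses the known enantioselective C–H insertion of donor/donor rhodium carbenes. It sets out from 21, which is O-alkylated with 4-methoxybenzyl chloride 2 (K2CO3, DMF) to the ring-A 4-methoxybenzyl ether ketone F1. Condensation with hydrazine hydrate (EtOH, AcOH cat., reflux) gives the hydrazone F2. Oxidation with MnO2 (CH2Cl2, 0 °C) gives the diaryldiazomethane F3, which is filtered and treated with Rh2(R-PTAD)4, dirhodium tetrakis[(R)-N-phthaloyl-1-adamantylglycinate], or its mirror image, whichever delivers C3 S. Insertion into the activated O-benzylic C–H bond is expected to outrun reaction with the neighbouring styrene and, by the precedent of this reaction class, to give mainly the 2,3-cis dihydrobenzofuran F4. Brief treatment with CF3CO2H (CH2Cl2, 0 °C) should equilibrate C2 through the 4-methoxybenzylic cation to the trans compound, where the route is rejoined at 28.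

2. Step 6. Discrimination between the two enantiotopic benzylic hydrogens may be eroded by the additional ortho methoxy group, or carbene dimerisation may compete at the low temperature needed for selectivity. The fallback keeps the same bond formation but adds a chiral auxiliary for double stereodifferentiation. It sets out from 7, which is saponified (LiOH, THF/H2O) to the arylacetic acid F5 and esterified (DCC, DMAP, CH2Cl2) with the matched enantiomer of 2-hydroxy-1-(pyrrolidin-1-yl)propan-1-one to the lactamide ester F6. Diazo transfer (p-ABSA, DBU) gives the diazo ester F7. Insertion with Rh2(S-DOSP)4, dirhodium tetrakis[(S)-N-(4-dodecylbenzenesulfonyl)prolinate] (CH2Cl2, −40 °C), should give the dihydrobenzofuran auxiliary ester F8, with auxiliary and catalyst paired for C2' R. NaOMe in MeOH then exchanges the auxiliary for methyl and settles C3' trans, rejoining the route at 10.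

3. Step 8. The benzylic C3' radical may dimerise or be reduced to the protodecarboxylated compound faster than nickel captures it, and capture may not be fully anti to the C2' aryl group. The fallback replaces photochemical radical generation by a redox-active ester and an arylzinc reagent. It sets out from 11, which is converted (N-hydroxyphthalimide, N,N'-diisopropylcarbodiimide, DMAP cat., CH2Cl2) into the N-acyloxyphthalimide F9. Bromide 12 is converted (Mg, LiCl, THF; then ZnCl2) into (3,5-dimethoxyphenyl)zinc chloride F10. Coupling of the two with NiCl2(dme) and 4,4'-di-tert-butyl-2,2'-bipyridine (THF/DMF, rt; 1 M HCl work-up) should give the trans arylated compound, rejoining the route at 13.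

**Further compounds**

F1 | step 17 | {2-[(4-methoxybenzyl)oxy]-4-methoxy-6-[(E)-2-(4-methoxyphenyl)ethenyl]phenyl}[(2R,3R)-3-(3,5-dimethoxyphenyl)-7-methoxy-2-(4-methoxyphenyl)-2,3-dihydro-1-benzofuran-5-yl]methanone | COc1ccc(/C=C/c2cc(OC)cc(OCc3ccc(OC)cc3)c2C(=O)c2cc(OC)c3c(c2)[C@@H](c2cc(OC)cc(OC)c2)[C@H](c2ccc(OC)cc2)O3)cc1
F2 | step 17 | hydrazone of F1 | COc1ccc(/C=C/c2cc(OC)cc(OCc3ccc(OC)cc3)c2C(=NN)c2cc(OC)c3c(c2)[C@@H](c2cc(OC)cc(OC)c2)[C@H](c2ccc(OC)cc2)O3)cc1
F3 | step 17 | diaryldiazomethane from F2 | COc1ccc(/C=C/c2cc(OC)cc(OCc3ccc(OC)cc3)c2C(=[N+]=[N-])c2cc(OC)c3c(c2)[C@@H](c2cc(OC)cc(OC)c2)[C@H](c2ccc(OC)cc2)O3)cc1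
F4 | step 17 | (2R,3S)-3-[(2R,3R)-3-(3,5-dimethoxyphenyl)-7-methoxy-2-(4-methoxyphenyl)-2,3-dihydro-1-benzofuran-5-yl]-6-methoxy-2-(4-methoxyphenyl)-4-[(E)-2-(4-methoxyphenyl)ethenyl]-2,3-dihydro-1-benzofuran (2,3-cis isomer of 28) | COc1ccc(/C=C/c2cc(OC)cc3c2[C@H](c2cc(OC)c4c(c2)[C@@H](c2cc(OC)cc(OC)c2)[C@H](c2ccc(OC)cc2)O4)[C@H](c2ccc(OC)cc2)O3)cc1
F5 | step 6 | 2-{5-(1,3-dioxolan-2-yl)-3-methoxy-2-[(4-methoxybenzyl)oxy]phenyl}acetic acid | OC(=O)Cc1cc(C2OCCO2)cc(OC)c1OCc1ccc(OC)cc1
F6 | step 6 | 1-oxo-1-(pyrrolidin-1-yl)propan-2-yl 2-{5-(1,3-dioxolan-2-yl)-3-methoxy-2-[(4-methoxybenzyl)oxy]phenyl}acetate (one enantiomer; lactamide stereochemistry not shown in F6–F8) | CC(OC(=O)Cc1cc(C2OCCO2)cc(OC)c1OCc1ccc(OC)cc1)C(=O)N1CCCC1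
F7 | step 6 | 1-oxo-1-(pyrrolidin-1-yl)propan-2-yl 2-diazo-2-{5-(1,3-dioxolan-2-yl)-3-methoxy-2-[(4-methoxybenzyl)oxy]phenyl}acetate | CC(OC(=O)C(=[N+]=[N-])c1cc(C2OCCO2)cc(OC)c1OCc1ccc(OC)cc1)C(=O)N1CCCC1
F8 | step 6 | 1-oxo-1-(pyrrolidin-1-yl)propan-2-yl (2R,3R)-5-(1,3-dioxolan-2-yl)-7-methoxy-2-(4-methoxyphenyl)-2,3-dihydro-1-benzofuran-3-carboxylate | C1COC(O1)c1cc(OC)c2c(c1)[C@@H](C(=O)OC(C)C(=O)N1CCCC1)[C@H](c1ccc(OC)cc1)O2
F9 | step 8 | 1,3-dioxoisoindolin-2-yl (2R,3R)-5-(1,3-dioxolan-2-yl)-7-methoxy-2-(4-methoxyphenyl)-2,3-dihydro-1-benzofuran-3-carboxylate | C1COC(O1)c1cc(OC)c2c(c1)[C@@H](C(=O)ON1C(=O)c3ccccc3C1=O)[C@H](c1ccc(OC)cc1)O2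
F10 | step 8 | (3,5-dimethoxyphenyl)zinc chloride | COc1cc([Zn]Cl)cc(OC)c1
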